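**Retrosynthetic overview**
1. The target is the isovanillate ester of an (S)-humulatrienol; the ester is made last by acylation with phenol-protected isovanillic acid.
2. The 2-substituted diene comes from Wittig methylenation of an 11-membered (2E,8E)-dienone. This is the only ring built (the arene is bought), and it is closed by intramolecular Horner–Wadsworth–Emmons olefination next to the CMe2 carbon.
3. The keto-phosphonate aldehyde comes from γ-alkylation of the dianion of dimethyl (2-oxopropyl)phosphonate with an (E)-allylic bromide.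
4. The allylic bromide comes from an (S,E)-δ-hydroxy-β-methyl enoate, made in the key step: an intermolecular catalytic asymmetric vinylogous Mukaiyama aldol that forms the CH(OH)–CH2 bond and sets both the stereocentre and the E-trisubstituted alkene.
5. The aldol partners are a C6 aldehyde from 2,2-dimethylpent-4-enal and the silyl dienolate of methyl 3-methylbut-2-enoate.

Assumption: the carbinol centre of the target is (S) (CIP order O > CH2CMe2 > CH2C(Me)= > H). The sense of induction stated for the chiral catalyst in step 5 is from recollection of the literature model and should be confirmed on compound 9 by Mosher ester analysis; both catalyst enantiomers are available.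

**Step 1**
Reactants: 1 2,2-dimethylpent-4-enal
Product: 2 2,2-dimethylpent-4-en-1-ol
Conditions: NaBH4, MeOH, 0 °C
Reagents that add atoms: none
Why: Chemoselective borohydride reduction of the aldehyde leaves the terminal alkene untouched.

**Step 2**
Reactants: 2 2,2-dimethylpent-4-en-1-ol
Product: 3 1-{[(2,2-dimethylpent-4-en-1-yl)oxy]methyl}-4-methoxybenzene
Conditions: NaH, PMBCl, cat. Bu4NI, DMF, 0 °C → rt
Reagents that add atoms: 4-methoxybenzyl chloride, COc1ccc(CCl)cc1
Why: Williamson etherification gives a PMB ether that survives Lewis acid, hydride and strong base and is later removed oxidatively next to a silyl ether.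

**Step 3**
Reactants: 3 1-{[(2,2-dimethylpent-4-en-1-yl)oxy]methyl}-4-methoxybenzene
Product: 4 4-[(4-methoxybenzyl)oxy]-3,3-dimethylbutanal
Conditions: OsO4 (2 mol %), NaIO4, 2,6-lutidine, dioxane/H2O 3:1, rt
Reagents that add atoms: osmium tetroxide (catalytic oxygen carrier), O=[Os](=O)(=O)=O; sodium periodate (terminal oxygen source), [Na+].[O-]I(=O)(=O)=O
Why: Lemieux–Johnson oxidative cleavage of the terminal alkene avoids exposing the electron-rich PMB ring to ozone, and lutidine suppresses over-oxidation.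

**Step 4**
Reactants: 5 methyl 3-methylbut-2-enoate
Product: 7 tert-butyl[(1-methoxy-3-methylbuta-1,3-dien-1-yl)oxy]dimethylsilane, via lithium dienolate 6 (not isolated)
Conditions: LDA (commercial solution), THF/DMPU, −78 °C; then TBSCl, −78 °C → rt; distil
Reagents that add atoms: tert-butyldimethylsilyl chloride, CC(C)(C)[Si](C)(C)Cl
Why: Kinetic γ-deprotonation of the senecioate and O-silylation of the extended enolate give the silyl ketene acetal (dienolate) needed for the vinylogous aldol.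

**Step 5 (key step)**
Reactants: 4 4-[(4-methoxybenzyl)oxy]-3,3-dimethylbutanal; 7 tert-butyl[(1-methoxy-3-methylbuta-1,3-dien-1-yl)oxy]dimethylsilane
Product: 9 methyl (2E,5S)-5-hydroxy-8-[(4-methoxybenzyl)oxy]-3,7,7-trimethyloct-2-enoate, via trichlorosilyl aldolate 8 (not isolated)
Conditions: SiCl4 (1.1 eq), (S,S)-Denmark binaphthyldiamine bisphosphoramide (5 mol %), i-Pr2NEt (10 mol %), CH2Cl2, −72 → −50 °C; then sat. aq. NaHCO3
Reagents that add atoms: none
Why: In this Denmark Lewis-base-activated SiCl4 vinylogous Mukaiyama aldol the bulky chiral trichlorosilyl cation–aldehyde complex forces γ-attack through an open transition state with the s-trans dienolate (giving the E-alkene), and the (S,S)-catalyst is chosen to expose the Si face of 4, which gives the (S)-carbinol.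

**Step 6**
Reactants: 9 methyl (2E,5S)-5-hydroxy-8-[(4-methoxybenzyl)oxy]-3,7,7-trimethyloct-2-enoate
Product: 10 methyl (2E,5S)-5-[(tert-butyldimethylsilyl)oxy]-8-[(4-methoxybenzyl)oxy]-3,7,7-trimethyloct-2-enoate
Conditions: TBSCl, imidazole, DMF, rt
Reagents that add atoms: tert-butyldimethylsilyl chloride, CC(C)(C)[Si](C)(C)Cl
Why: Standard silylation protects the secondary alcohol without touching the stereocentre, and the E-enoate cannot lactonise.

**Step 7**
Reactants: 10 methyl (2E,5S)-5-[(tert-butyldimethylsilyl)oxy]-8-[(4-methoxybenzyl)oxy]-3,7,7-trimethyloct-2-enoate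
Product: 11 (2E,5S)-5-[(tert-butyldimethylsilyl)oxy]-8-[(4-methoxybenzyl)oxy]-3,7,7-trimethyloct-2-en-1-ol
Conditions: DIBAL-H (2.5 eq), CH2Cl2, −78 °C; Rochelle salt work-up
Reagents that add atoms: none
Why: DIBAL-H 1,2-reduction of the enoate gives the allylic alcohol with the alkene geometry retained.

**Step 8**
Reactants: 11 (2E,5S)-5-[(tert-butyldimethylsilyl)oxy]-8-[(4-methoxybenzyl)oxy]-3,7,7-trimethyloct-2-en-1-ol
Product: 12 (2E,5S)-1-bromo-5-[(tert-butyldimethylsilyl)oxy]-8-[(4-methoxybenzyl)oxy]-3,7,7-trimethyloct-2-ene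
Conditions: CBr4, PPh3, 2,6-lutidine, CH2Cl2, 0 °C; used directly
Reagents that add atoms: carbon tetrabromide, BrC(Br)(Br)Br
Why: The Appel reaction converts the primary allylic alcohol into the bromide under near-neutral conditions without allylic transposition or E/Z scrambling.

**Step 9**
Reactants: 12 (2E,5S)-1-bromo-5-[(tert-butyldimethylsilyl)oxy]-8-[(4-methoxybenzyl)oxy]-3,7,7-trimethyloct-2-ene; 13 dimethyl (2-oxopropyl)phosphonate
Product: 15 dimethyl [(5E,8S)-8-[(tert-butyldimethylsilyl)oxy]-11-[(4-methoxybenzyl)oxy]-6,10,10-trimethyl-2-oxoundec-5-en-1-yl]phosphonate, via phosphonate dianion 14 (not isolated)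
Conditions: 13, NaH, THF, 0 °C; n-BuLi, 0 °C; then 12, 0 °C → rt; AcOH quench
Reagents that add atoms: none
Why: The more basic terminal (γ) carbanion of the β-ketophosphonate dianion undergoes SN2 alkylation with the primary allylic bromide (Grieco dianion alkylation), which installs the three remaining ring carbons and the HWE handle in one step.

**Step 10**
Reactants: 15 dimethyl [(5E,8S)-8-[(tert-butyldimethylsilyl)oxy]-11-[(4-methoxybenzyl)oxy]-6,10,10-trimethyl-2-oxoundec-5-en-1-yl]phosphonate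
Product: 16 dimethyl [(5E,8S)-8-[(tert-butyldimethylsilyl)oxy]-11-hydroxy-6,10,10-trimethyl-2-oxoundec-5-en-1-yl]phosphonate
Conditions: DDQ, CH2Cl2/pH 7 buffer 10:1, 0 °C → rt
Reagents that add atoms: none
Why: Oxidative PMB cleavage with DDQ is orthogonal to the TBS ether, the trisubstituted alkene and the β-ketophosphonate.

**Step 11**
Reactants: 16 dimethyl [(5E,8S)-8-[(tert-butyldimethylsilyl)oxy]-11-hydroxy-6,10,10-trimethyl-2-oxoundec-5-en-1-yl]phosphonate
Product: 17 dimethyl [(5E,8S)-8-[(tert-butyldimethylsilyl)oxy]-6,10,10-trimethyl-2,11-dioxoundec-5-en-1-yl]phosphonate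
Conditions: Dess–Martin periodinane, CH2Cl2, 0 °C → rt
Reagents that add atoms: none
Why: Dess–Martin oxidation of the neopentyl alcohol gives a non-enolisable α,α-dimethyl aldehyde and tolerates the β-ketophosphonate.

**Step 12**
Reactants: 17 dimethyl [(5E,8S)-8-[(tert-butyldimethylsilyl)oxy]-6,10,10-trimethyl-2,11-dioxoundec-5-en-1-yl]phosphonate
Product: 18 (2E,6S,8E)-6-[(tert-butyldimethylsilyl)oxy]-4,4,8-trimethylcycloundeca-2,8-dien-1-one
Conditions: LiCl, i-Pr2NEt, MeCN, 1 mM (slow addition of 17), rt → 50 °C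
Reagents that add atoms: none
Why: Intramolecular Horner–Wadsworth–Emmons olefination under Masamune–Roush conditions closes the 11-membered ring as the E-enone; the aldehyde cannot enolise or self-condense, and the gem-dimethyl group and two E-alkenes pre-organise the chain.

**Step 13**
Reactants: 18 (2E,6S,8E)-6-[(tert-butyldimethylsilyl)oxy]-4,4,8-trimethylcycloundeca-2,8-dien-1-one
Product: 19 tert-butyldimethyl{[(1S,3E,8E)-3,10,10-trimethyl-7-methylidenecycloundeca-3,8-dien-1-yl]oxy}silane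
Conditions: Ph3PCH3Br, KOtBu, THF, 0 °C → rt
Reagents that add atoms: methyltriphenylphosphonium bromide, C[P+](c1ccccc1)(c1ccccc1)c1ccccc1.[Br-]
Why: Wittig methylenation adds 1,2 to the enone carbonyl and gives the exocyclic 2-substituted 1,3-diene; the enone has no γ-hydrogens, so it cannot deconjugate.

**Step 14**
Reactants: 19 tert-butyldimethyl{[(1S,3E,8E)-3,10,10-trimethyl-7-methylidenecycloundeca-3,8-dien-1-yl]oxy}silane
Product: 20 (1S,3E,8E)-3,10,10-trimethyl-7-methylidenecycloundeca-3,8-dien-1-ol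
Conditions: TBAF, THF, rt → 40 °C
Reagents that add atoms: none
Why: Fluoride desilylation is non-acidic, so the acid-sensitive diene is preserved and the carbinol configuration is untouched.

**Step 15**
Reactants: 21 3-hydroxy-4-methoxybenzoic acid (isovanillic acid)
Product: 23 3-[(tert-butyldimethylsilyl)oxy]-4-methoxybenzoic acid, via bis-silyl derivative 22 (not isolated)
Conditions: TBSCl (2.5 eq), imidazole, DMF, rt; then AcOH/THF/H2O 3:1:1, rt
Reagents that add atoms: tert-butyldimethylsilyl chloride, CC(C)(C)[Si](C)(C)Cl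
Why: Exhaustive silylation followed by selective hydrolysis of the much more labile silyl ester leaves the aryl silyl ether and frees the acid.

**Step 16**
Reactants: 20 (1S,3E,8E)-3,10,10-trimethyl-7-methylidenecycloundeca-3,8-dien-1-ol; 23 3-[(tert-butyldimethylsilyl)oxy]-4-methoxybenzoic acid
Product: 24 (1S,3E,8E)-3,10,10-trimethyl-7-methylidenecycloundeca-3,8-dien-1-yl 3-[(tert-butyldimethylsilyl)oxy]-4-methoxybenzoate
Conditions: EDC·HCl, DMAP, CH2Cl2, rt
Reagents that add atoms: none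
Why: Steglich esterification acylates the secondary alcohol at oxygen, so the (S) configuration is retained, and the masked phenol cannot compete.

**Step 17**
Reactants: 24 (1S,3E,8E)-3,10,10-trimethyl-7-methylidenecycloundeca-3,8-dien-1-yl 3-[(tert-butyldimethylsilyl)oxy]-4-methoxybenzoate
Product: 25 (1S,3E,8E)-3,10,10-trimethyl-7-methylidenecycloundeca-3,8-dien-1-yl 3-hydroxy-4-methoxybenzoate
Conditions: TBAF (1.1 eq), AcOH (1.2 eq), THF, 0 °C
Reagents that add atoms: none
Why: Aryl silyl ethers are cleaved within minutes by buffered fluoride, conditions under which the benzoate ester and the triene are inert.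

**Compound list**
1 | 2,2-dimethylpent-4-enal | C=CCC(C)(C)C=O | starting material
2 | 2,2-dimethylpent-4-en-1-ol | C=CCC(C)(C)CO | intermediate
3 | 1-{[(2,2-dimethylpent-4-en-1-yl)oxy]methyl}-4-methoxybenzene | C=CCC(C)(C)COCc1ccc(OC)cc1 | intermediate
4 | 4-[(4-methoxybenzyl)oxy]-3,3-dimethylbutanal | O=CCC(C)(C)COCc1ccc(OC)cc1 | intermediate
5 | methyl 3-methylbut-2-enoate | COC(=O)C=C(C)C | starting material
6 | lithium dienolate of methyl 3-methylbut-2-enoate (lithium 1-methoxy-3-methylbuta-1,3-dien-1-olate) | [Li+].C=C(C)C=C([O-])OC | intermediate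
7 | tert-butyl[(1-methoxy-3-methylbuta-1,3-dien-1-yl)oxy]dimethylsilane (drawn 1Z; ketene-acetal geometry does not affect the product) | C=C(C)/C=C(/OC)O[Si](C)(C)C(C)(C)C | intermediate
8 | methyl (2E,5S)-8-[(4-methoxybenzyl)oxy]-3,7,7-trimethyl-5-[(trichlorosilyl)oxy]oct-2-enoate | COC(=O)/C=C(\C)C[C@H](O[Si](Cl)(Cl)Cl)CC(C)(C)COCc1ccc(OC)cc1 | intermediate
9 | methyl (2E,5S)-5-hydroxy-8-[(4-methoxybenzyl)oxy]-3,7,7-trimethyloct-2-enoate | COC(=O)/C=C(\C)C[C@H](O)CC(C)(C)COCc1ccc(OC)cc1 | intermediate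
10 | methyl (2E,5S)-5-[(tert-butyldimethylsilyl)oxy]-8-[(4-methoxybenzyl)oxy]-3,7,7-trimethyloct-2-enoate | COC(=O)/C=C(\C)C[C@H](O[Si](C)(C)C(C)(C)C)CC(C)(C)COCc1ccc(OC)cc1 | intermediate
11 | (2E,5S)-5-[(tert-butyldimethylsilyl)oxy]-8-[(4-methoxybenzyl)oxy]-3,7,7-trimethyloct-2-en-1-ol | OC/C=C(\C)C[C@H](O[Si](C)(C)C(C)(C)C)CC(C)(C)COCc1ccc(OC)cc1 | intermediate
12 | (2E,5S)-1-bromo-5-[(tert-butyldimethylsilyl)oxy]-8-[(4-methoxybenzyl)oxy]-3,7,7-trimethyloct-2-ene | BrC/C=C(\C)C[C@H](O[Si](C)(C)C(C)(C)C)CC(C)(C)COCc1ccc(OC)cc1 | intermediate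
13 | dimethyl (2-oxopropyl)phosphonate | CC(=O)CP(=O)(OC)OC | starting material
14 | sodium lithium dianion of dimethyl (2-oxopropyl)phosphonate | [Na+].[Li+].[CH2-]C(=O)[CH-]P(=O)(OC)OC | intermediate
15 | dimethyl [(5E,8S)-8-[(tert-butyldimethylsilyl)oxy]-11-[(4-methoxybenzyl)oxy]-6,10,10-trimethyl-2-oxoundec-5-en-1-yl]phosphonate | COP(=O)(OC)CC(=O)CC/C=C(\C)C[C@H](O[Si](C)(C)C(C)(C)C)CC(C)(C)COCc1ccc(OC)cc1 | intermediate
16 | dimethyl [(5E,8S)-8-[(tert-butyldimethylsilyl)oxy]-11-hydroxy-6,10,10-trimethyl-2-oxoundec-5-en-1-yl]phosphonate | COP(=O)(OC)CC(=O)CC/C=C(\C)C[C@H](O[Si](C)(C)C(C)(C)C)CC(C)(C)CO | intermediate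
17 | dimethyl [(5E,8S)-8-[(tert-butyldimethylsilyl)oxy]-6,10,10-trimethyl-2,11-dioxoundec-5-en-1-yl]phosphonate | COP(=O)(OC)CC(=O)CC/C=C(\C)C[C@H](O[Si](C)(C)C(C)(C)C)CC(C)(C)C=O | intermediate
18 | (2E,6S,8E)-6-[(tert-butyldimethylsilyl)oxy]-4,4,8-trimethylcycloundeca-2,8-dien-1-one | O=C1/C=C/C(C)(C)C[C@@H](O[Si](C)(C)C(C)(C)C)C/C(C)=C/CC1 | intermediate
19 | tert-butyldimethyl{[(1S,3E,8E)-3,10,10-trimethyl-7-methylidenecycloundeca-3,8-dien-1-yl]oxy}silane | C=C1/C=C/C(C)(C)C[C@@H](O[Si](C)(C)C(C)(C)C)C/C(C)=C/CC1 | intermediate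
20 | (1S,3E,8E)-3,10,10-trimethyl-7-methylidenecycloundeca-3,8-dien-1-ol | C=C1/C=C/C(C)(C)C[C@@H](O)C/C(C)=C/CC1 | intermediate
21 | 3-hydroxy-4-methoxybenzoic acid (isovanillic acid) | COc1ccc(C(=O)O)cc1O | starting material
22 | tert-butyldimethylsilyl 3-[(tert-butyldimethylsilyl)oxy]-4-methoxybenzoate | COc1ccc(C(=O)O[Si](C)(C)C(C)(C)C)cc1O[Si](C)(C)C(C)(C)C | intermediate
23 | 3-[(tert-butyldimethylsilyl)oxy]-4-methoxybenzoic acid | COc1ccc(C(=O)O)cc1O[Si](C)(C)C(C)(C)C | intermediate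
24 | (1S,3E,8E)-3,10,10-trimethyl-7-methylidenecycloundeca-3,8-dien-1-yl 3-[(tert-butyldimethylsilyl)oxy]-4-methoxybenzoate | C=C1/C=C/C(C)(C)C[C@@H](OC(=O)c2ccc(OC)c(O[Si](C)(C)C(C)(C)C)c2)C/C(C)=C/CC1 | intermediate
25 | (1S,3E,8E)-3,10,10-trimethyl-7-methylidenecycloundeca-3,8-dien-1-yl 3-hydroxy-4-methoxybenzoate (CNP0220645.1) | C=C1/C=C/C(C)(C)C[C@@H](OC(=O)c2ccc(OC)c(O)c2)C/C(C)=C/CC1 | target

**Totals**
Total step count: 17.
Longest linear sequence: 15 steps (1 → 25 through steps 1–3, 5–14, 16 and 17); steps 4 and 15 are side branches.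

**Three steps most likely to fail, with fallbacks**

Step 5 (asymmetric vinylogous aldol). Aliphatic aldehydes are the slowest substrates for the SiCl4/phosphoramide system, so yield or ee may be inadequate. The fallback sets out from aldehyde 4 and returns at enoate 10, replacing the aldol by an asymmetric carbonyl allylation and building the trisubstituted alkene separately. Brown allylation of 4 with (−)-Ipc2B(allyl) (from (+)-α-pinene; Si-face addition; Et2O, −78 °C, then NaOH/H2O2) gives (4S)-1-[(4-methoxybenzyl)oxy]-2,2-dimethylhept-6-en-4-ol F1. Silylation (TBSCl, imidazole) gives tert-butyl{[(4S)-1-[(4-methoxybenzyl)oxy]-2,2-dimethylhept-6-en-4-yl]oxy}dimethylsilane F2. Lemieux–Johnson cleavage gives (3R)-3-[(tert-butyldimethylsilyl)oxy]-6-[(4-methoxybenzyl)oxy]-5,5-dimethylhexanal F3 (the descriptor changes only because of CIP priorities). Ohira–Bestmann homologation (dimethyl (1-diazo-2-oxopropyl)phosphonate, K2CO3, MeOH) gives tert-butyl{[(4S)-7-[(4-methoxybenzyl)oxy]-6,6-dimethylhept-1-yn-4-yl]oxy}dimethylsilane F4. Negishi carboalumination (AlMe3, cat. Cp2ZrCl2, CH2Cl2) and trapping of the (E)-alkenylalane with methyl chloroformate then gives 10 with the E-methyl-branched enoate set by syn-addition.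

Step 12 (11-membered HWE macrocyclisation). Medium-ring strain and a hindered neopentyl aldehyde may favour dimers. The fallback sets out from bromide 12 and returns at enone 18, closing the same bond by an intramolecular Nozaki–Hiyama–Kishi reaction. Alkylation of the lithium enolate of N-methoxy-N-methylacetamide (LDA, THF, −78 °C) with 12 gives (4E,7S)-7-[(tert-butyldimethylsilyl)oxy]-N-methoxy-10-[(4-methoxybenzyl)oxy]-N,5,9,9-tetramethyldec-4-enamide F5. DDQ gives (4E,7S)-7-[(tert-butyldimethylsilyl)oxy]-10-hydroxy-N-methoxy-N,5,9,9-tetramethyldec-4-enamide F6. Dess–Martin oxidation gives (4E,7S)-7-[(tert-butyldimethylsilyl)oxy]-N-methoxy-N,5,9,9-tetramethyl-10-oxodec-4-enamide F7. Takai olefination (CrCl2, CHI3, THF) gives (4E,7S,10E)-7-[(tert-butyldimethylsilyl)oxy]-11-iodo-N-methoxy-N,5,9,9-tetramethylundeca-4,10-dienamide F8. DIBAL-H at −78 °C gives (4E,7S,10E)-7-[(tert-butyldimethylsilyl)oxy]-11-iodo-5,9,9-trimethylundeca-4,10-dienal F9. CrCl2/cat. NiCl2 in DMSO at 2 mM closes the ring to (2E,6S,8E)-6-[(tert-butyldimethylsilyl)oxy]-4,4,8-trimethylcycloundeca-2,8-dien-1-ol F10 (both C1 epimers), and Dess–Martin oxidation converges on 18.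

Step 13 (methylenation of the macrocyclic enone). The ylide may enolise the hindered, possibly twisted enone instead of adding. The fallback sets out from 18 and returns at 19 by a stepwise Peterson olefination. The non-basic organocerium reagent from Me3SiCH2Li and CeCl3 (THF, −78 °C) adds 1,2 to give (2E,6S,8E)-6-[(tert-butyldimethylsilyl)oxy]-4,4,8-trimethyl-1-[(trimethylsilyl)methyl]cycloundeca-2,8-dien-1-ol F11 (C1 epimers, both usable). KH in THF then effects syn-elimination to 19 without acid, so the diene is not exposed to cationic rearrangement.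

**Further compounds**
F1 | step 5 | (4S)-1-[(4-methoxybenzyl)oxy]-2,2-dimethylhept-6-en-4-ol | C=CC[C@H](O)CC(C)(C)COCc1ccc(OC)cc1
F2 | step 5 | tert-butyl{[(4S)-1-[(4-methoxybenzyl)oxy]-2,2-dimethylhept-6-en-4-yl]oxy}dimethylsilane | C=CC[C@H](O[Si](C)(C)C(C)(C)C)CC(C)(C)COCc1ccc(OC)cc1
F3 | step 5 | (3R)-3-[(tert-butyldimethylsilyl)oxy]-6-[(4-methoxybenzyl)oxy]-5,5-dimethylhexanal | O=CC[C@H](O[Si](C)(C)C(C)(C)C)CC(C)(C)COCc1ccc(OC)cc1
F4 | step 5 | tert-butyl{[(4S)-7-[(4-methoxybenzyl)oxy]-6,6-dimethylhept-1-yn-4-yl]oxy}dimethylsilane | C#CC[C@H](O[Si](C)(C)C(C)(C)C)CC(C)(C)COCc1ccc(OC)cc1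
F5 | step 12 | (4E,7S)-7-[(tert-butyldimethylsilyl)oxy]-N-methoxy-10-[(4-methoxybenzyl)oxy]-N,5,9,9-tetramethyldec-4-enamide | CON(C)C(=O)CC/C=C(\C)C[C@H](O[Si](C)(C)C(C)(C)C)CC(C)(C)COCc1ccc(OC)cc1
F6 | step 12 | (4E,7S)-7-[(tert-butyldimethylsilyl)oxy]-10-hydroxy-N-methoxy-N,5,9,9-tetramethyldec-4-enamide | CON(C)C(=O)CC/C=C(\C)C[C@H](O[Si](C)(C)C(C)(C)C)CC(C)(C)CO
F7 | step 12 | (4E,7S)-7-[(tert-butyldimethylsilyl)oxy]-N-methoxy-N,5,9,9-tetramethyl-10-oxodec-4-enamide | CON(C)C(=O)CC/C=C(\C)C[C@H](O[Si](C)(C)C(C)(C)C)CC(C)(C)C=O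
F8 | step 12 | (4E,7S,10E)-7-[(tert-butyldimethylsilyl)oxy]-11-iodo-N-methoxy-N,5,9,9-tetramethylundeca-4,10-dienamide | CON(C)C(=O)CC/C=C(\C)C[C@H](O[Si](C)(C)C(C)(C)C)CC(C)(C)/C=C/I
F9 | step 12 | (4E,7S,10E)-7-[(tert-butyldimethylsilyl)oxy]-11-iodo-5,9,9-trimethylundeca-4,10-dienal | O=CCC/C=C(\C)C[C@H](O[Si](C)(C)C(C)(C)C)CC(C)(C)/C=C/I
F10 | step 12 | (2E,6S,8E)-6-[(tert-butyldimethylsilyl)oxy]-4,4,8-trimethylcycloundeca-2,8-dien-1-ol (C1 epimers) | OC1/C=C/C(C)(C)C[C@@H](O[Si](C)(C)C(C)(C)C)C/C(C)=C/CC1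
F11 | step 13 | (2E,6S,8E)-6-[(tert-butyldimethylsilyl)oxy]-4,4,8-trimethyl-1-[(trimethylsilyl)methyl]cycloundeca-2,8-dien-1-ol (C1 epimers) | C[Si](C)(C)CC1(O)/C=C/C(C)(C)C[C@@H](O[Si](C)(C)C(C)(C)C)C/C(C)=C/CC1
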